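Ring B is built onto the finished chromone instead of being coupled on as an arene. Cutting the C1'–C2' and C5'–C6' bonds leads to a 2-ethynylchromone (rings A and C carrying the C8 prenyl group and O3, O5, O7 as MOM ethers) and a 1-methoxy-2-prenyl-3-silyloxybutadiene. A single Diels–Alder/aromatization operation closes ring B and transfers the diene substituents into its 1,3,4-pattern: the prenyl group lands on C3', ortho to the C4' hydroxyl and meta to C1', so no Friedel–Crafts prenylation of a phenol is needed. Conjugation of the alkyne with the C4 carbonyl through C2=C3 polarizes it and fixes the orientation. Acid then removes the three MOM groups.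

Key step: step 13

Remark: base-mediated formylation of a methyl n-alkyl ketone is assumed to go mainly at the methyl group, so the C3 enol derivative needed for the diene is made regiospecifically by conjugate addition to but-3-en-2-one; the O3 atom is installed on the acetophenone before ring C is closed.

Step 1
Reactants: 1 2,4,6-trihydroxyacetophenone; 2 prenyl bromide (1-bromo-3-methylbut-2-ene)
Product: 3 1-[2,4,6-trihydroxy-3-(3-methylbut-2-en-1-yl)phenyl]ethan-1-one
Conditions: DBU, THF, 0 °C → rt (0.9 equiv of 2)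
Reagents that add atoms: none
Why: Direct nuclear C-prenylation of the ambident phloroglucinol phenoxide; C3 and C5 are equivalent, so mono-alkylation gives one constitution, and a small deficit of bromide limits bis-prenylation.

Step 2
Reactants: 3 1-[2,4,6-trihydroxy-3-(3-methylbut-2-en-1-yl)phenyl]ethan-1-one
Product: 4 1-[2-hydroxy-4,6-bis(methoxymethoxy)-3-(3-methylbut-2-en-1-yl)phenyl]ethan-1-one
Conditions: MOMCl (2.2 equiv), iPr2NEt, CH2Cl2, 0 °C → rt
Reagents that add atoms: chloromethyl methyl ether, COCCl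
Why: Williamson-type acetal ether formation at the para hydroxyl and at the less hindered ortho hydroxyl; the hydroxyl flanked by acetyl and prenyl stays as the chelated phenol and later becomes O1, which places the prenyl group at C8.

Step 3
Reactants: 4 1-[2-hydroxy-4,6-bis(methoxymethoxy)-3-(3-methylbut-2-en-1-yl)phenyl]ethan-1-one
Product: 6 2-hydroxy-1-[2-hydroxy-4,6-bis(methoxymethoxy)-3-(3-methylbut-2-en-1-yl)phenyl]ethan-1-one, via disodium enolate phenoxide 5 (not isolated)
Conditions: NaN(SiMe3)2 (2.3 equiv), THF, −78 °C; 2-(phenylsulfonyl)-3-phenyloxaziridine (1.1 equiv), −78 °C; AcOH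
Reagents that add atoms: 2-(phenylsulfonyl)-3-phenyloxaziridine, O=S(=O)(c1ccccc1)N1OC1c1ccccc1
Why: Davis oxidation: the sodium enolate of the methyl ketone attacks the electrophilic oxaziridine oxygen, and at −78 °C the reagent should leave the prenyl alkene and the arene untouched.

Step 4
Reactants: 6 2-hydroxy-1-[2-hydroxy-4,6-bis(methoxymethoxy)-3-(3-methylbut-2-en-1-yl)phenyl]ethan-1-one
Product: 7 1-[2-hydroxy-4,6-bis(methoxymethoxy)-3-(3-methylbut-2-en-1-yl)phenyl]-2-(methoxymethoxy)ethan-1-one
Conditions: MOMCl (1.2 equiv), iPr2NEt, CH2Cl2, 0 °C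
Reagents that add atoms: chloromethyl methyl ether, COCCl
Why: Acetal ether formation at the primary alcohol, which is far more reactive than the hindered, chelated phenol that already survived step 2.

Step 5
Reactants: 7 1-[2-hydroxy-4,6-bis(methoxymethoxy)-3-(3-methylbut-2-en-1-yl)phenyl]-2-(methoxymethoxy)ethan-1-one; 8 N,N-dimethylformamide dimethyl acetal
Product: 10 3,5,7-tris(methoxymethoxy)-8-(3-methylbut-2-en-1-yl)-4H-chromen-4-one, via enaminone 9 (not isolated)
Conditions: toluene, 100 °C; then AcOH, 50 °C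
Reagents that add atoms: none
Why: Enaminone route to chromones: condensation at the α-alkoxy methylene, then conjugate addition of the free phenol and loss of dimethylamine closes ring C with C2 still unsubstituted.

Step 6
Reactants: 10 3,5,7-tris(methoxymethoxy)-8-(3-methylbut-2-en-1-yl)-4H-chromen-4-one
Product: 12 2-iodo-3,5,7-tris(methoxymethoxy)-8-(3-methylbut-2-en-1-yl)-4H-chromen-4-one, via 2-lithiochromone 11 (not isolated)
Conditions: LiN(iPr)2 (1.2 equiv), THF, −78 °C; I2, −78 → −40 °C; aq. Na2S2O3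
Reagents that add atoms: iodine, II
Why: Deprotonative metalation–iodination: C2–H is the most acidic C–H (vinylic, on the carbon bound to the ring oxygen, β to the carbonyl) and the neighbouring MOM ether coordinates lithium, so the carbanion forms at C2 and is trapped by iodine.

Step 7
Reactants: 12 2-iodo-3,5,7-tris(methoxymethoxy)-8-(3-methylbut-2-en-1-yl)-4H-chromen-4-one; 13 trimethylsilylacetylene
Product: 14 3,5,7-tris(methoxymethoxy)-8-(3-methylbut-2-en-1-yl)-2-[(trimethylsilyl)ethynyl]-4H-chromen-4-one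
Conditions: Pd(PPh3)2Cl2 (3 mol %), CuI (5 mol %), Et3N, THF, rt
Reagents that add atoms: none
Why: Sonogashira coupling; the 2-iodochromone is a vinylogous acyl iodide and should add readily to zerovalent palladium at room temperature.

Step 8
Reactants: 14 3,5,7-tris(methoxymethoxy)-8-(3-methylbut-2-en-1-yl)-2-[(trimethylsilyl)ethynyl]-4H-chromen-4-one
Product: 15 2-ethynyl-3,5,7-tris(methoxymethoxy)-8-(3-methylbut-2-en-1-yl)-4H-chromen-4-one
Conditions: Bu4NF, AcOH, THF, −20 → 0 °C
Reagents that add atoms: none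
Why: Fluoride-induced protodesilylation of the alkynylsilane; the acetic acid buffer keeps nucleophiles from adding to the electrophilic terminal alkyne.

Step 9
Reactants: 16 but-3-en-2-one; 17 (2-methylprop-1-en-1-yl)magnesium bromide
Product: 18 trimethyl[(6-methylhepta-2,5-dien-2-yl)oxy]silane (E/Z mixture)
Conditions: CuBr·SMe2 (5 mol %), Me3SiCl, DMPU, THF, −78 °C; Et3N
Reagents that add atoms: chlorotrimethylsilane, C[Si](C)(C)Cl
Why: Copper-catalysed, chlorosilane-accelerated conjugate addition of the alkenyl Grignard reagent; the enolate is silylated where it forms, so the enol double bond sits only on the C3 side of the ketone.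

Step 10
Reactants: 18 trimethyl[(6-methylhepta-2,5-dien-2-yl)oxy]silane; 19 trimethyl orthoformate
Product: 20 3-(dimethoxymethyl)-6-methylhept-5-en-2-one (racemic)
Conditions: Me3SiOTf (5 mol %), CH2Cl2, −78 °C; pyridine quench
Reagents that add atoms: none
Why: Mukaiyama-type addition of the silyl enol ether to the dimethoxycarbenium ion released from the orthoformate; the C–C bond can form only at the enol carbon, and the racemic stereocenter is removed in the next step.

Step 11
Reactants: 20 3-(dimethoxymethyl)-6-methylhept-5-en-2-one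
Product: 21 (3E)-3-(methoxymethylidene)-6-methylhept-5-en-2-one
Conditions: DBU (0.2 equiv), toluene, 100 °C, 4 Å MS
Reagents that add atoms: none
Why: E1cB elimination of methanol from the β-keto acetal gives the conjugated β-methoxy enone, and reversible addition–elimination should settle on the E isomer (methoxy anti to acetyl).

Step 12
Reactants: 21 (3E)-3-(methoxymethylidene)-6-methylhept-5-en-2-one
Product: 22 (E)-1-methoxy-2-(3-methylbut-2-en-1-yl)-3-(trimethylsilyloxy)buta-1,3-diene
Conditions: Me3SiOTf, Et3N, Et2O, −10 → 0 °C; bulb-to-bulb distillation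
Reagents that add atoms: trimethylsilyl trifluoromethanesulfonate, C[Si](C)(C)OS(=O)(=O)C(F)(F)F
Why: Soft enolisation and O-silylation of the methyl ketone (the only α-hydrogens), the standard way to 1-methoxy-3-silyloxydienes; the E enol ether geometry is retained.

Step 13
Reactants: 15 2-ethynyl-3,5,7-tris(methoxymethoxy)-8-(3-methylbut-2-en-1-yl)-4H-chromen-4-one; 22 (E)-1-methoxy-2-(3-methylbut-2-en-1-yl)-3-(trimethylsilyloxy)buta-1,3-diene
Product: 25 2-[4-hydroxy-3-(3-methylbut-2-en-1-yl)phenyl]-3,5,7-tris(methoxymethoxy)-8-(3-methylbut-2-en-1-yl)-4H-chromen-4-one, via methoxycyclohexadiene cycloadduct 23 (not isolated), via aryl trimethylsilyl ether 24 (not isolated)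
Conditions: toluene, 120 °C, sealed tube, BHT (cat.), 3 equiv of 22; then K2CO3 (cat.), MeOH, rt
Reagents that add atoms: none
Why: A normal-electron-demand Diels–Alder reaction: the diene HOMO has its largest coefficient at the unsubstituted CH2 terminus, and the LUMO of the alkyne, conjugated with the C4 carbonyl through the C2=C3 bond of ring C (a vinylogous ynone), has its largest coefficient at the terminal carbon, so these atoms bond first in a concerted but asynchronous [4+2] transition state while the methoxy-bearing terminus bonds to the alkyne carbon attached to C2. The closest known reaction type is the cycloaddition of 1-methoxy-3-silyloxydienes with acetylenic ketones and esters followed by loss of methanol to give para-acyl phenols; the chromone-conjugated alkyne is a new member of that dienophile class. Ring B is closed in this one intermolecular cycloaddition, which forms C1'–C2' and C5'–C6'; cycloadduct 23 should then lose methanol by 1,4-elimination (aromatization as driving force) to give 24, and methanolic carbonate cleaves the silyl ether and also aromatizes any surviving 23 by enol ether cleavage and E1cB loss of methoxide. The only new stereocenter, the methoxy carbon of 23, disappears on aromatization, so no stereocontrol is needed. The selectivity required is regiochemical, and it is secured by the matched donor (C1 methoxy, C3 silyloxy) and acceptor (C4=O through C3=C2) polarization, which sends the diene C2 prenyl group to C3' next to the C4' oxygen; the electron-rich prenyl alkenes and the tetrasubstituted, donor-flanked C2=C3 bond should not compete as dienophiles.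

Step 14
Reactants: 25 2-[4-hydroxy-3-(3-methylbut-2-en-1-yl)phenyl]-3,5,7-tris(methoxymethoxy)-8-(3-methylbut-2-en-1-yl)-4H-chromen-4-one
Product: 26 broussoflavonol F
Conditions: 3 M aq. HCl, MeOH, 45 °C
Reagents that add atoms: none
Why: Acid-catalysed transacetalisation of the three MOM ethers to dimethoxymethane; mild acid and moderate temperature are chosen so that the prenyl groups ortho to the freed C7 and C4' hydroxyls should not cyclise to chromans.

Compound list
1 | 2,4,6-trihydroxyacetophenone | CC(=O)c1c(O)cc(O)cc1O | starting material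
2 | prenyl bromide (1-bromo-3-methylbut-2-ene) | CC(C)=CCBr | starting material
3 | 1-[2,4,6-trihydroxy-3-(3-methylbut-2-en-1-yl)phenyl]ethan-1-one | CC(=O)c1c(O)cc(O)c(CC=C(C)C)c1O | intermediate
4 | 1-[2-hydroxy-4,6-bis(methoxymethoxy)-3-(3-methylbut-2-en-1-yl)phenyl]ethan-1-one | CC(=O)c1c(OCOC)cc(OCOC)c(CC=C(C)C)c1O | intermediate
5 | disodium 1-[2-oxido-4,6-bis(methoxymethoxy)-3-(3-methylbut-2-en-1-yl)phenyl]ethen-1-olate | [Na+].[Na+].C=C([O-])c1c(OCOC)cc(OCOC)c(CC=C(C)C)c1[O-] | intermediate
6 | 2-hydroxy-1-[2-hydroxy-4,6-bis(methoxymethoxy)-3-(3-methylbut-2-en-1-yl)phenyl]ethan-1-one | OCC(=O)c1c(OCOC)cc(OCOC)c(CC=C(C)C)c1O | intermediate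
7 | 1-[2-hydroxy-4,6-bis(methoxymethoxy)-3-(3-methylbut-2-en-1-yl)phenyl]-2-(methoxymethoxy)ethan-1-one | COCOCC(=O)c1c(OCOC)cc(OCOC)c(CC=C(C)C)c1O | intermediate
8 | N,N-dimethylformamide dimethyl acetal | COC(OC)N(C)C | starting material
9 | 3-(dimethylamino)-1-[2-hydroxy-4,6-bis(methoxymethoxy)-3-(3-methylbut-2-en-1-yl)phenyl]-2-(methoxymethoxy)prop-2-en-1-one (double bond geometry not defined) | CN(C)C=C(OCOC)C(=O)c1c(OCOC)cc(OCOC)c(CC=C(C)C)c1O | intermediate
10 | 3,5,7-tris(methoxymethoxy)-8-(3-methylbut-2-en-1-yl)-4H-chromen-4-one | COCOc1coc2c(CC=C(C)C)c(OCOC)cc(OCOC)c2c1=O | intermediate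
11 | [3,5,7-tris(methoxymethoxy)-8-(3-methylbut-2-en-1-yl)-4-oxo-4H-chromen-2-yl]lithium | [Li]c1oc2c(CC=C(C)C)c(OCOC)cc(OCOC)c2c(=O)c1OCOC | intermediate
12 | 2-iodo-3,5,7-tris(methoxymethoxy)-8-(3-methylbut-2-en-1-yl)-4H-chromen-4-one | COCOc1c(I)oc2c(CC=C(C)C)c(OCOC)cc(OCOC)c2c1=O | intermediate
13 | trimethylsilylacetylene | C#C[Si](C)(C)C | starting material
14 | 3,5,7-tris(methoxymethoxy)-8-(3-methylbut-2-en-1-yl)-2-[(trimethylsilyl)ethynyl]-4H-chromen-4-one | COCOc1c(C#C[Si](C)(C)C)oc2c(CC=C(C)C)c(OCOC)cc(OCOC)c2c1=O | intermediate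
15 | 2-ethynyl-3,5,7-tris(methoxymethoxy)-8-(3-methylbut-2-en-1-yl)-4H-chromen-4-one | C#Cc1oc2c(CC=C(C)C)c(OCOC)cc(OCOC)c2c(=O)c1OCOC | intermediate
16 | but-3-en-2-one | CC(=O)C=C | starting material
17 | (2-methylprop-1-en-1-yl)magnesium bromide | CC(C)=C[Mg]Br | starting material
18 | trimethyl[(6-methylhepta-2,5-dien-2-yl)oxy]silane (E/Z mixture at the enol double bond) | CC(=CCC=C(C)C)O[Si](C)(C)C | intermediate
19 | trimethyl orthoformate | COC(OC)OC | starting material
20 | 3-(dimethoxymethyl)-6-methylhept-5-en-2-one (racemic) | CC(=O)C(CC=C(C)C)C(OC)OC | intermediate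
21 | (3E)-3-(methoxymethylidene)-6-methylhept-5-en-2-one | CO/C=C(/C(C)=O)CC=C(C)C | intermediate
22 | (E)-1-methoxy-2-(3-methylbut-2-en-1-yl)-3-(trimethylsilyloxy)buta-1,3-diene | CO/C=C(/C(=C)O[Si](C)(C)C)CC=C(C)C | intermediate
23 | 2-[6-methoxy-5-(3-methylbut-2-en-1-yl)-4-(trimethylsilyloxy)cyclohexa-1,4-dien-1-yl]-3,5,7-tris(methoxymethoxy)-8-(3-methylbut-2-en-1-yl)-4H-chromen-4-one (racemic) | COC1C(CC=C(C)C)=C(O[Si](C)(C)C)CC=C1c1oc2c(CC=C(C)C)c(OCOC)cc(OCOC)c2c(=O)c1OCOC | intermediate
24 | 3,5,7-tris(methoxymethoxy)-8-(3-methylbut-2-en-1-yl)-2-[3-(3-methylbut-2-en-1-yl)-4-(trimethylsilyloxy)phenyl]-4H-chromen-4-one | CC(C)=CCc1cc(-c2oc3c(CC=C(C)C)c(OCOC)cc(OCOC)c3c(=O)c2OCOC)ccc1O[Si](C)(C)C | intermediate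
25 | 2-[4-hydroxy-3-(3-methylbut-2-en-1-yl)phenyl]-3,5,7-tris(methoxymethoxy)-8-(3-methylbut-2-en-1-yl)-4H-chromen-4-one | CC(C)=CCc1cc(-c2oc3c(CC=C(C)C)c(OCOC)cc(OCOC)c3c(=O)c2OCOC)ccc1O | intermediate
26 | broussoflavonol F, 3,5,7-trihydroxy-2-[4-hydroxy-3-(3-methylbut-2-en-1-yl)phenyl]-8-(3-methylbut-2-en-1-yl)-4H-chromen-4-one (no stereocenters) | CC(C)=CCc1cc(-c2oc3c(CC=C(C)C)c(O)cc(O)c3c(=O)c2O)ccc1O | target

Total step count: 14.
Longest linear sequence: 10 steps (steps 1–8, 13 and 14); the diene branch is steps 9–12.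

Steps most likely to fail

1. Step 13. The alkyne is activated only through the vinylogous carbonyl and carries a donor at C3, so the cycloaddition may be slow enough that thermal decomposition or desilylation of the diene outruns it. Fallback (cross-coupling in place of cycloaddition), setting out from iodide 12 and returning at 25: 4-bromophenol is ortho-C-prenylated as its sodium salt (NaH, toluene) with 2 to give 4-bromo-2-(3-methylbut-2-en-1-yl)phenol F1. Miyaura borylation (B2pin2, Pd(dppf)Cl2, KOAc, dioxane, 80 °C) gives 2-(3-methylbut-2-en-1-yl)-4-(4,4,5,5-tetramethyl-1,3,2-dioxaborolan-2-yl)phenol F2. Suzuki–Miyaura coupling of F2 with 12 (Pd(PPh3)4, K2CO3, dioxane–water, 80 °C) should give 25.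

2. Step 3. Enolisation of the phenoxide ketone may be incomplete, the product alkoxide may be oxidized further, or the enolate may add to the sulfonimine that the oxidant leaves behind. Fallback (the O3 atom is introduced after ring closure), setting out from 4 and returning at 10: 4 is condensed with 8 to (2E)-3-(dimethylamino)-1-[2-hydroxy-4,6-bis(methoxymethoxy)-3-(3-methylbut-2-en-1-yl)phenyl]prop-2-en-1-one F3. This is cyclised (AcOH) to 5,7-bis(methoxymethoxy)-8-(3-methylbut-2-en-1-yl)-4H-chromen-4-one F4. Weitz–Scheffer epoxidation (H2O2, NaOH, MeOH–CH2Cl2, 0 °C), which attacks the enone and not the prenyl alkene, gives racemic cis-2,3-epoxy-5,7-bis(methoxymethoxy)-8-(3-methylbut-2-en-1-yl)chroman-4-one F5. Catalytic pyridinium tosylate opens the epoxide at the acetal-like C2, and tautomerisation gives 3-hydroxy-5,7-bis(methoxymethoxy)-8-(3-methylbut-2-en-1-yl)-4H-chromen-4-one F6. MOMCl and iPr2NEt then give 10.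

3. Step 6. The amide base or the C2 carbanion may add to the pyrone ring of a second molecule, or metalation may occur at another site, so that the iodide is not formed cleanly. Fallback (C2 carries its carbon substituent from the ring-forming step, no C–H metalation), setting out from 7 and returning at 15: Claisen condensation of 7 with diethyl oxalate (LiN(SiMe3)2, THF) gives ethyl 4-[2-hydroxy-4,6-bis(methoxymethoxy)-3-(3-methylbut-2-en-1-yl)phenyl]-3-(methoxymethoxy)-2,4-dioxobutanoate F7. Cyclodehydration (AcOH, 60 °C) gives ethyl 3,5,7-tris(methoxymethoxy)-8-(3-methylbut-2-en-1-yl)-4-oxo-4H-chromene-2-carboxylate F8. NaBH4 (MeOH, 0 °C) reduces the activated ester to 2-(hydroxymethyl)-3,5,7-tris(methoxymethoxy)-8-(3-methylbut-2-en-1-yl)-4H-chromen-4-one F9. MnO2 gives 3,5,7-tris(methoxymethoxy)-8-(3-methylbut-2-en-1-yl)-4-oxo-4H-chromene-2-carbaldehyde F10. Ohira–Bestmann homologation (dimethyl (1-diazo-2-oxopropyl)phosphonate, K2CO3, MeOH, 0 °C) then gives 15.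

Further compounds
F1 | step 13 | 4-bromo-2-(3-methylbut-2-en-1-yl)phenol | CC(C)=CCc1cc(Br)ccc1O
F2 | step 13 | 2-(3-methylbut-2-en-1-yl)-4-(4,4,5,5-tetramethyl-1,3,2-dioxaborolan-2-yl)phenol | CC(C)=CCc1cc(B2OC(C)(C)C(C)(C)O2)ccc1O
F3 | step 3 | (2E)-3-(dimethylamino)-1-[2-hydroxy-4,6-bis(methoxymethoxy)-3-(3-methylbut-2-en-1-yl)phenyl]prop-2-en-1-one | CN(C)/C=C/C(=O)c1c(OCOC)cc(OCOC)c(CC=C(C)C)c1O
F4 | step 3 | 5,7-bis(methoxymethoxy)-8-(3-methylbut-2-en-1-yl)-4H-chromen-4-one | O=c1ccoc2c(CC=C(C)C)c(OCOC)cc(OCOC)c12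
F5 | step 3 | cis-2,3-epoxy-5,7-bis(methoxymethoxy)-8-(3-methylbut-2-en-1-yl)chroman-4-one (racemic) | O=C1C3OC3Oc2c(CC=C(C)C)c(OCOC)cc(OCOC)c12
F6 | step 3 | 3-hydroxy-5,7-bis(methoxymethoxy)-8-(3-methylbut-2-en-1-yl)-4H-chromen-4-one | O=c1c(O)coc2c(CC=C(C)C)c(OCOC)cc(OCOC)c12
F7 | step 6 | ethyl 4-[2-hydroxy-4,6-bis(methoxymethoxy)-3-(3-methylbut-2-en-1-yl)phenyl]-3-(methoxymethoxy)-2,4-dioxobutanoate (racemic) | CCOC(=O)C(=O)C(OCOC)C(=O)c1c(OCOC)cc(OCOC)c(CC=C(C)C)c1O
F8 | step 6 | ethyl 3,5,7-tris(methoxymethoxy)-8-(3-methylbut-2-en-1-yl)-4-oxo-4H-chromene-2-carboxylate | CCOC(=O)c1oc2c(CC=C(C)C)c(OCOC)cc(OCOC)c2c(=O)c1OCOC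
F9 | step 6 | 2-(hydroxymethyl)-3,5,7-tris(methoxymethoxy)-8-(3-methylbut-2-en-1-yl)-4H-chromen-4-one | OCc1oc2c(CC=C(C)C)c(OCOC)cc(OCOC)c2c(=O)c1OCOC
F10 | step 6 | 3,5,7-tris(methoxymethoxy)-8-(3-methylbut-2-en-1-yl)-4-oxo-4H-chromene-2-carbaldehyde | O=Cc1oc2c(CC=C(C)C)c(OCOC)cc(OCOC)c2c(=O)c1OCOC
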